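**Strategy.** Everything rests on cutting the trans-dihydrobenzofuran at O1–C2 and C3–C9', so that C2–C3 becomes the alkene of an E-2-hydroxystilbene linking ring B (syringyl) to ring C (vanillin-derived). The key step exploits the ring C phenol oxygen lying ortho to that C2=C3 alkene, with C9' being one carbon at the ester level: a palladium-mediated oxycyclisation with CO and methanol forms both bonds, closes the furan ring and sets C2 and C3 trans in one operation. Its precursor is the Heck product of 5-iodovanillin and 3,5-dimethoxy-4-silyloxystyrene, with free phenol and aldehyde. The erythro guaiacylglycerol arm is then built on the ring B oxygen.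

Key step: step 4

Assumption: the sense of induction of the chiral ligand in step 8 is assigned by analogy and must be confirmed on the first run; the antipodal ligand is used if the opposite sense is found. The enantiomer of the ligand in step 4 is chosen so that (2R,3R)-8 is formed, which must also be confirmed on the first run.

**Route**

Step 1
Reactants: 1 syringaldehyde (4-hydroxy-3,5-dimethoxybenzaldehyde)
Product: 2 3,5-dimethoxy-4-(triisopropylsilyloxy)benzaldehyde
Conditions: TIPSCl, imidazole, DMAP (cat.), DMF, rt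
Reagents that add atoms: triisopropylsilyl chloride, CC(C)[Si](Cl)(C(C)C)C(C)C
Why: O-silylation of an acidic phenol (silyl ether formation); the bulky triisopropylsilyl group should survive the ylide, the amine base of the Heck step and methanol, and it keeps the para oxygen of ring B a donor for the key step.

Step 2
Reactants: 2 3,5-dimethoxy-4-(triisopropylsilyloxy)benzaldehyde
Product: 3 3,5-dimethoxy-4-(triisopropylsilyloxy)styrene
Conditions: Ph3PCH3Br (1.3 equiv), KOtBu (1.2 equiv), THF, 0 °C; then 2, 0 °C → rt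
Reagents that add atoms: methyltriphenylphosphonium bromide, C[P+](c1ccccc1)(c1ccccc1)c1ccccc1.[Br-]
Why: Wittig methylenation of an aryl aldehyde with the preformed unstabilised ylide, run with the base as the limiting reagent so that no alkoxide is left to attack the aryl silyl ether.

Step 3
Reactants: 3 3,5-dimethoxy-4-(triisopropylsilyloxy)styrene; 4 5-iodovanillin (4-hydroxy-3-iodo-5-methoxybenzaldehyde)
Product: 5 (E)-4-hydroxy-3-{2-[3,5-dimethoxy-4-(triisopropylsilyloxy)phenyl]ethenyl}-5-methoxybenzaldehyde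
Conditions: Pd(OAc)2 (5 mol%), P(o-tolyl)3 (10 mol%), Et3N, DMF (degassed), 90 °C
Reagents that add atoms: none
Why: Mizoroki–Heck reaction, in which the aryl iodide adds to zerovalent palladium, the aryl group is delivered to the unsubstituted terminus of the styrene and syn β-hydride elimination should give the E-stilbene with the free phenol and aldehyde untouched.

Step 4
Reactants: 5 (E)-4-hydroxy-3-{2-[3,5-dimethoxy-4-(triisopropylsilyloxy)phenyl]ethenyl}-5-methoxybenzaldehyde; 6 carbon monoxide; 7 methanol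
Product: 8 methyl (2R,3R)-2-[3,5-dimethoxy-4-(triisopropylsilyloxy)phenyl]-5-formyl-7-methoxy-2,3-dihydro-1-benzofuran-3-carboxylate (trans)
Conditions: Pd(OCOCF3)2 (10 mol%), 2,2'-isopropylidenebis(4-phenyl-2-oxazoline) (12 mol%, enantiomer giving (2R,3R)-8), p-benzoquinone (2 equiv), CO (1 atm, balloon), MeOH/CH2Cl2 1:1, 0 °C → rt
Reagents that add atoms: carbon monoxide, [C-]#[O+]; methanol, CO
Why: Proposed new method: the bis(oxazoline) complex of divalent palladium should bind one face of the C2=C3 alkene, the ring C phenol then adds anti at C2 (the benzylic carbon activated by donor ring B), the resulting C3–palladium bond inserts CO with retention, methanol cleaves the acyl complex and p-benzoquinone returns zerovalent palladium to the divalent state. The closest known reactions are the alkoxycarbonylative cyclisation of alkenols, the cyclisation–carbonylation of 2-alkynylphenols to benzofuran-3-carboxylates and the enantioselective Wacker-type cyclisation of 2-allylphenols; what has not been shown is this cascade on a stilbene alkene with endo ring closure. The furan ring closes in the 5-endo-trig mode, open here because the alkene is activated by the metal and because attack at C3 would require a four-membered ring. C2 is controlled by the chiral ligand through the alkene face it leaves open to the phenol, and C3 follows from anti addition of oxygen and the ester carbon across the E-alkene, which gives the trans (2R,3R) ester, also the more stable diastereomer. The step needs CO insertion to outrun β-hydride elimination towards the 2-arylbenzofuran and needs a single oxypalladation pathway: the C3–palladium bond is a π-benzyl on ring C, which together with the chelating ligand and the CO atmosphere leaves no free cis site for elimination, and a syn insertion would have to bridge O1 and C3 across the forming ring. The first run shows which ligand enantiomer delivers the 2R series.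

Step 5
Reactants: 8 methyl (2R,3R)-2-[3,5-dimethoxy-4-(triisopropylsilyloxy)phenyl]-5-formyl-7-methoxy-2,3-dihydro-1-benzofuran-3-carboxylate
Product: 9 methyl (2R,3R)-2-[3,5-dimethoxy-4-(triisopropylsilyloxy)phenyl]-5-(1,3-dioxolan-2-yl)-7-methoxy-2,3-dihydro-1-benzofuran-3-carboxylate
Conditions: TMSOCH2CH2OTMS, TMSOTf (cat.), CH2Cl2, −78 → −20 °C; pyridine quench
Reagents that add atoms: 1,2-bis(trimethylsilyloxy)ethane, C[Si](C)(C)OCCO[Si](C)(C)C
Why: Noyori acetalisation under aprotic, cold conditions that should leave the ester, the epimerisable C3 and the aryl silyl ether alone; the aldehyde is masked only now because an acetal para to a free phenol would be too labile for step 4.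

Step 6
Reactants: 9 methyl (2R,3R)-2-[3,5-dimethoxy-4-(triisopropylsilyloxy)phenyl]-5-(1,3-dioxolan-2-yl)-7-methoxy-2,3-dihydro-1-benzofuran-3-carboxylate
Product: 10 {(2R,3S)-2-[3,5-dimethoxy-4-(triisopropylsilyloxy)phenyl]-5-(1,3-dioxolan-2-yl)-7-methoxy-2,3-dihydro-1-benzofuran-3-yl}methanol
Conditions: LiAlH4, THF, 0 °C; aq. potassium sodium tartrate
Reagents that add atoms: none
Why: Hydride reduction of the methyl ester to the C9' primary alcohol, fast enough at 0 °C that C3 is not deprotonated (its descriptor changes to S only through the priority rules) and inert towards the dioxolane and the hindered aryl silyl ether.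

Step 7
Reactants: 10 {(2R,3S)-2-[3,5-dimethoxy-4-(triisopropylsilyloxy)phenyl]-5-(1,3-dioxolan-2-yl)-7-methoxy-2,3-dihydro-1-benzofuran-3-yl}methanol
Product: 11 4-[(2R,3S)-5-(1,3-dioxolan-2-yl)-3-(hydroxymethyl)-7-methoxy-2,3-dihydro-1-benzofuran-2-yl]-2,6-dimethoxyphenol
Conditions: TBAF, AcOH, THF, 0 °C
Reagents that add atoms: none
Why: Fluoride cleavage of the aryl silyl ether, buffered with acetic acid so that the ring B phenoxide para to the C2 benzylic ether is protonated at once.

Step 8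
Reactants: 11 4-[(2R,3S)-5-(1,3-dioxolan-2-yl)-3-(hydroxymethyl)-7-methoxy-2,3-dihydro-1-benzofuran-2-yl]-2,6-dimethoxyphenol; 12 2-vinyloxirane (racemic)
Product: 13 (2S)-2-{4-[(2R,3S)-5-(1,3-dioxolan-2-yl)-3-(hydroxymethyl)-7-methoxy-2,3-dihydro-1-benzofuran-2-yl]-2,6-dimethoxyphenoxy}but-3-en-1-ol
Conditions: Pd2(dba)3·CHCl3 (2 mol%), (1R,2R)-N,N'-bis[2-(diphenylphosphino)benzoyl]cyclohexane-1,2-diamine ((R,R)-DACH-phenyl Trost ligand, 6 mol%), CH2Cl2, rt
Reagents that add atoms: none
Why: Tsuji–Trost allylic etherification run as a dynamic kinetic asymmetric transformation, in which zerovalent palladium opens the epoxide to interconverting π-allyl complexes, the liberated alkoxide directs the phenol to the internal carbon and the ligand sets C8'' as S, while the much less acidic C9' alcohol should not compete.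

Step 9
Reactants: 13 (2S)-2-{4-[(2R,3S)-5-(1,3-dioxolan-2-yl)-3-(hydroxymethyl)-7-methoxy-2,3-dihydro-1-benzofuran-2-yl]-2,6-dimethoxyphenoxy}but-3-en-1-ol
Product: 14 the bis(tert-butyldimethylsilyl) ether of 13 (both primary hydroxyls silylated; 2S at the allylic ether carbon, 2R,3S in the dihydrobenzofuran)
Conditions: TBSCl (2.5 equiv), imidazole, DMF, rt
Reagents that add atoms: tert-butyldimethylsilyl chloride, CC(C)(C)[Si](C)(C)Cl
Why: Silylation of both primary alcohols in one operation; the silyl ethers are non-chelating, which serves the Felkin–Anh addition of step 12, and they leave together with the phenol silyl ether at the end.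

Step 10
Reactants: 14 the bis(tert-butyldimethylsilyl) ether of 13
Product: 16 (2R)-2-{4-[(2R,3S)-3-(tert-butyldimethylsilyloxymethyl)-5-(1,3-dioxolan-2-yl)-7-methoxy-2,3-dihydro-1-benzofuran-2-yl]-2,6-dimethoxyphenoxy}-3-(tert-butyldimethylsilyloxy)propanal, via vicinal diol 15 (not isolated)
Conditions: OsO4 (2 mol%), NaIO4 (4 equiv), 2,6-lutidine, dioxane/H2O 3:1, rt; used crude at once
Reagents that add atoms: osmium tetroxide, O=[Os](=O)(=O)=O (catalytic oxygen carrier); sodium periodate, [Na+].[O-]I(=O)(=O)=O (restores it)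
Why: Lemieux–Johnson oxidation, which cleaves the terminal alkene without ozone (which would attack the electron-rich rings), with 2,6-lutidine keeping the medium near neutral so that C8'' and the dioxolane should be untouched.

Step 11
Reactants: 17 4-bromo-2-methoxyphenol
Product: 18 (4-bromo-2-methoxyphenoxy)(tert-butyl)dimethylsilane
Conditions: TBSCl, imidazole, CH2Cl2, rt
Reagents that add atoms: tert-butyldimethylsilyl chloride, CC(C)(C)[Si](C)(C)Cl
Why: Phenol silylation, so that the aryl bromide can be turned into a Grignard reagent.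

Step 12
Reactants: 18 (4-bromo-2-methoxyphenoxy)(tert-butyl)dimethylsilane; 16 the (2R)-α-aryloxy aldehyde
Product: 20 (1S,2R)-1-[4-(tert-butyldimethylsilyloxy)-3-methoxyphenyl]-2-{4-[(2R,3S)-3-(tert-butyldimethylsilyloxymethyl)-5-(1,3-dioxolan-2-yl)-7-methoxy-2,3-dihydro-1-benzofuran-2-yl]-2,6-dimethoxyphenoxy}-3-(tert-butyldimethylsilyloxy)propan-1-ol, via arylmagnesium bromide 19 (not isolated)
Conditions: 18 (2 equiv), Mg turnings, BrCH2CH2Br (cat.), THF, 45 °C; then 16, THF, −78 °C; H2O, then aq. NH4Cl wash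
Reagents that add atoms: none
Why: Grignard addition to an α-aryloxy aldehyde under polar Felkin–Anh control: with the C8''–OAr bond anti to the incoming aryl group, and with silyl ethers and THF disfavouring chelation, attack past the hydrogen should give the 1,2-anti (erythro) alcohol and so set C7'' as S.

Step 13
Reactants: 20 the erythro (1S,2R) tris-silyl acetal
Product: 22 (2R,3S)-2-(4-{[(1S,2R)-1,3-dihydroxy-1-(4-hydroxy-3-methoxyphenyl)propan-2-yl]oxy}-3,5-dimethoxyphenyl)-3-(hydroxymethyl)-7-methoxy-2,3-dihydro-1-benzofuran-5-carbaldehyde (the target), via acetal tetraol 21 (not isolated)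
Conditions: TBAF (4 equiv), AcOH (4 equiv), THF, 0 °C → rt; then 0.5 M aq. HCl, 0 °C → rt
Reagents that add atoms: water, O
Why: Buffered fluoride desilylation followed in the same flask by acid hydrolysis of the dioxolane of an electron-rich aryl aldehyde, under conditions too mild to ionise the C7'' benzylic alcohol or the C2 benzylic ether, so all four stereocentres should be retained.

**Compound list**

1 | syringaldehyde (4-hydroxy-3,5-dimethoxybenzaldehyde) | COc1cc(C=O)cc(OC)c1O | starting material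
2 | 3,5-dimethoxy-4-(triisopropylsilyloxy)benzaldehyde | COc1cc(C=O)cc(OC)c1O[Si](C(C)C)(C(C)C)C(C)C | intermediate
3 | 3,5-dimethoxy-4-(triisopropylsilyloxy)styrene | COc1cc(C=C)cc(OC)c1O[Si](C(C)C)(C(C)C)C(C)C | intermediate
4 | 5-iodovanillin (4-hydroxy-3-iodo-5-methoxybenzaldehyde) | COc1cc(C=O)cc(I)c1O | starting material
5 | (E)-4-hydroxy-3-{2-[3,5-dimethoxy-4-(triisopropylsilyloxy)phenyl]ethenyl}-5-methoxybenzaldehyde | COc1cc(/C=C/c2cc(C=O)cc(OC)c2O)cc(OC)c1O[Si](C(C)C)(C(C)C)C(C)C | intermediate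
6 | carbon monoxide | [C-]#[O+] | starting material
7 | methanol | CO | starting material
8 | methyl (2R,3R)-2-[3,5-dimethoxy-4-(triisopropylsilyloxy)phenyl]-5-formyl-7-methoxy-2,3-dihydro-1-benzofuran-3-carboxylate (trans) | COc1cc([C@@H]2Oc3c(OC)cc(C=O)cc3[C@H]2C(=O)OC)cc(OC)c1O[Si](C(C)C)(C(C)C)C(C)C | intermediate
9 | methyl (2R,3R)-2-[3,5-dimethoxy-4-(triisopropylsilyloxy)phenyl]-5-(1,3-dioxolan-2-yl)-7-methoxy-2,3-dihydro-1-benzofuran-3-carboxylate | COc1cc([C@@H]2Oc3c(OC)cc(C4OCCO4)cc3[C@H]2C(=O)OC)cc(OC)c1O[Si](C(C)C)(C(C)C)C(C)C | intermediate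
10 | {(2R,3S)-2-[3,5-dimethoxy-4-(triisopropylsilyloxy)phenyl]-5-(1,3-dioxolan-2-yl)-7-methoxy-2,3-dihydro-1-benzofuran-3-yl}methanol | COc1cc([C@@H]2Oc3c(OC)cc(C4OCCO4)cc3[C@H]2CO)cc(OC)c1O[Si](C(C)C)(C(C)C)C(C)C | intermediate
11 | 4-[(2R,3S)-5-(1,3-dioxolan-2-yl)-3-(hydroxymethyl)-7-methoxy-2,3-dihydro-1-benzofuran-2-yl]-2,6-dimethoxyphenol | COc1cc([C@@H]2Oc3c(OC)cc(C4OCCO4)cc3[C@H]2CO)cc(OC)c1O | intermediate
12 | 2-vinyloxirane (racemic) | C=CC1CO1 | starting material
13 | (2S)-2-{4-[(2R,3S)-5-(1,3-dioxolan-2-yl)-3-(hydroxymethyl)-7-methoxy-2,3-dihydro-1-benzofuran-2-yl]-2,6-dimethoxyphenoxy}but-3-en-1-ol | C=C[C@@H](CO)Oc1c(OC)cc([C@@H]2Oc3c(OC)cc(C4OCCO4)cc3[C@H]2CO)cc1OC | intermediate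
14 | bis(tert-butyldimethylsilyl) ether of 13 (both primary hydroxyls silylated) | C=C[C@@H](CO[Si](C)(C)C(C)(C)C)Oc1c(OC)cc([C@@H]2Oc3c(OC)cc(C4OCCO4)cc3[C@H]2CO[Si](C)(C)C(C)(C)C)cc1OC | intermediate
15 | (3R)-3-{4-[(2R,3S)-3-(tert-butyldimethylsilyloxymethyl)-5-(1,3-dioxolan-2-yl)-7-methoxy-2,3-dihydro-1-benzofuran-2-yl]-2,6-dimethoxyphenoxy}-4-(tert-butyldimethylsilyloxy)butane-1,2-diol (both C2 epimers) | OCC(O)[C@@H](CO[Si](C)(C)C(C)(C)C)Oc1c(OC)cc([C@@H]2Oc3c(OC)cc(C4OCCO4)cc3[C@H]2CO[Si](C)(C)C(C)(C)C)cc1OC | intermediate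
16 | (2R)-2-{4-[(2R,3S)-3-(tert-butyldimethylsilyloxymethyl)-5-(1,3-dioxolan-2-yl)-7-methoxy-2,3-dihydro-1-benzofuran-2-yl]-2,6-dimethoxyphenoxy}-3-(tert-butyldimethylsilyloxy)propanal | O=C[C@@H](CO[Si](C)(C)C(C)(C)C)Oc1c(OC)cc([C@@H]2Oc3c(OC)cc(C4OCCO4)cc3[C@H]2CO[Si](C)(C)C(C)(C)C)cc1OC | intermediate
17 | 4-bromo-2-methoxyphenol | COc1cc(Br)ccc1O | starting material
18 | (4-bromo-2-methoxyphenoxy)(tert-butyl)dimethylsilane | COc1cc(Br)ccc1O[Si](C)(C)C(C)(C)C | intermediate
19 | [4-(tert-butyldimethylsilyloxy)-3-methoxyphenyl]magnesium bromide | COc1cc([Mg]Br)ccc1O[Si](C)(C)C(C)(C)C | intermediate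
20 | (1S,2R)-1-[4-(tert-butyldimethylsilyloxy)-3-methoxyphenyl]-2-{4-[(2R,3S)-3-(tert-butyldimethylsilyloxymethyl)-5-(1,3-dioxolan-2-yl)-7-methoxy-2,3-dihydro-1-benzofuran-2-yl]-2,6-dimethoxyphenoxy}-3-(tert-butyldimethylsilyloxy)propan-1-ol | COc1cc([C@H](O)[C@@H](CO[Si](C)(C)C(C)(C)C)Oc2c(OC)cc([C@@H]3Oc4c(OC)cc(C5OCCO5)cc4[C@H]3CO[Si](C)(C)C(C)(C)C)cc2OC)ccc1O[Si](C)(C)C(C)(C)C | intermediate
21 | (1S,2R)-2-{4-[(2R,3S)-5-(1,3-dioxolan-2-yl)-3-(hydroxymethyl)-7-methoxy-2,3-dihydro-1-benzofuran-2-yl]-2,6-dimethoxyphenoxy}-1-(4-hydroxy-3-methoxyphenyl)propane-1,3-diol | COc1cc([C@H](O)[C@@H](CO)Oc2c(OC)cc([C@@H]3Oc4c(OC)cc(C5OCCO5)cc4[C@H]3CO)cc2OC)ccc1O | intermediate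
22 | (2R,3S)-2-(4-{[(1S,2R)-1,3-dihydroxy-1-(4-hydroxy-3-methoxyphenyl)propan-2-yl]oxy}-3,5-dimethoxyphenyl)-3-(hydroxymethyl)-7-methoxy-2,3-dihydro-1-benzofuran-5-carbaldehyde | COc1cc([C@H](O)[C@@H](CO)Oc2c(OC)cc([C@@H]3Oc4c(OC)cc(C=O)cc4[C@H]3CO)cc2OC)ccc1O | target

**Step count**

Total: 13 steps. Longest linear sequence: 12 steps (steps 1–10, 12 and 13); step 11 is a one-step side branch.

**Steps most likely to fail**

1. Step 4 (the new method). β-Hydride elimination from the C3–palladium intermediate may outpace CO insertion and drain material to the aromatic 2-arylbenzofuran. The ligand may also discriminate the two alkene faces poorly, or CO may reduce the catalyst before the alkene binds. The fallback uses known chemistry, sets out from 2 and 4 and returns at 9. Aldehyde 2 is reduced (NaBH4, MeOH, 0 °C) to [3,5-dimethoxy-4-(triisopropylsilyloxy)phenyl]methanol F1. F1 is joined to 5-iodovanillin 4 by Mitsunobu etherification (PPh3, DIAD, THF) to give 4-{[3,5-dimethoxy-4-(triisopropylsilyloxy)benzyl]oxy}-3-iodo-5-methoxybenzaldehyde F2. The aldehyde is masked (ethylene glycol, PPTS, benzene, reflux) as 2-(4-{[3,5-dimethoxy-4-(triisopropylsilyloxy)benzyl]oxy}-3-iodo-5-methoxyphenyl)-1,3-dioxolane F3. Palladium-catalysed α-arylation of the Reformatsky reagent BrZnCH2CO2Me (Pd(dba)2, P(t-Bu)3, THF) replaces iodine by the acetate arm and gives methyl 2-(2-{[3,5-dimethoxy-4-(triisopropylsilyloxy)benzyl]oxy}-5-(1,3-dioxolan-2-yl)-3-methoxyphenyl)acetate F4. Diazo transfer (4-acetamidobenzenesulfonyl azide, DBU, MeCN) gives methyl 2-diazo-2-(2-{[3,5-dimethoxy-4-(triisopropylsilyloxy)benzyl]oxy}-5-(1,3-dioxolan-2-yl)-3-methoxyphenyl)acetate F5. Enantioselective intramolecular carbenoid insertion into the benzylic ether C–H bond with Rh2(S-PTTL)4 (or its antipode, whichever gives 2R; toluene, −60 °C) forms C2–C3 and should give the cis ester methyl (2R,3S)-2-[3,5-dimethoxy-4-(triisopropylsilyloxy)phenyl]-5-(1,3-dioxolan-2-yl)-7-methoxy-2,3-dihydro-1-benzofuran-3-carboxylate F6. Epimerisation at C3 (catalytic NaOMe, MeOH, 0 °C) converts F6 into the trans ester 9, where the route resumes at step 6.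

2. Step 12. The aryl Grignard reagent may add with poor facial selectivity if magnesium is chelated by the aryloxy and methoxy oxygens in competition with the Felkin–Anh mode. The fallback sets out from 16 and 19 and returns at 20. The addition is run without regard to the C7'' outcome, which gives 20 mixed with the (1R,2R) threo epimer of 20 F7. The mixture is oxidised (Dess–Martin periodinane, NaHCO3, CH2Cl2, 0 °C) to the single (2R)-1-[4-(tert-butyldimethylsilyloxy)-3-methoxyphenyl]-2-aryloxy-3-(tert-butyldimethylsilyloxy)propan-1-one F8. F8 is reduced under chelation control (Zn(BH4)2, Et2O, −20 °C): hydride approaches the zinc chelate of the ketone and aryloxy oxygens from the side away from the C9'' arm, which should return the erythro alcohol 20. C7'' is then set by hydride delivery to a ketone instead of by carbon–carbon bond formation.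

3. Step 8. The hindered 2,6-dimethoxyphenol may attack the π-allyl complex slowly or at its terminal carbon (linear ether), or the π-allyl complexes may equilibrate incompletely and erode control at C8''. The fallback sets out from 10 and returns at 16. Alcohol 10 is silylated (TBSCl, imidazole, DMF) to the C9' tert-butyldimethylsilyl ether of 10 F9. The aryl silyl ether alone is cleaved by mild base (Cs2CO3, DMF/H2O, rt) to give 4-[(2R,3S)-3-(tert-butyldimethylsilyloxymethyl)-5-(1,3-dioxolan-2-yl)-7-methoxy-2,3-dihydro-1-benzofuran-2-yl]-2,6-dimethoxyphenol F10. Methyl (S)-glycerate is silylated at its primary hydroxyl (TBSCl, imidazole, CH2Cl2, 0 °C) to methyl (2S)-3-(tert-butyldimethylsilyloxy)-2-hydroxypropanoate F11. Mitsunobu etherification of F10 with F11 (PPh3, DIAD, toluene, 0 °C → rt) proceeds with inversion to methyl (2R)-2-{4-[(2R,3S)-3-(tert-butyldimethylsilyloxymethyl)-5-(1,3-dioxolan-2-yl)-7-methoxy-2,3-dihydro-1-benzofuran-2-yl]-2,6-dimethoxyphenoxy}-3-(tert-butyldimethylsilyloxy)propanoate F12. Reduction with i-Bu2AlH (CH2Cl2, −78 °C) gives aldehyde 16, where the route resumes at step 12. C8'' then comes from the chiral pool instead of from a catalyst.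

**Further compounds**

F1 | step 4 | [3,5-dimethoxy-4-(triisopropylsilyloxy)phenyl]methanol | COc1cc(CO)cc(OC)c1O[Si](C(C)C)(C(C)C)C(C)C
F2 | step 4 | 4-{[3,5-dimethoxy-4-(triisopropylsilyloxy)benzyl]oxy}-3-iodo-5-methoxybenzaldehyde | COc1cc(C=O)cc(I)c1OCc1cc(OC)c(O[Si](C(C)C)(C(C)C)C(C)C)c(OC)c1
F3 | step 4 | 2-(4-{[3,5-dimethoxy-4-(triisopropylsilyloxy)benzyl]oxy}-3-iodo-5-methoxyphenyl)-1,3-dioxolane | COc1cc(C2OCCO2)cc(I)c1OCc1cc(OC)c(O[Si](C(C)C)(C(C)C)C(C)C)c(OC)c1
F4 | step 4 | methyl 2-(2-{[3,5-dimethoxy-4-(triisopropylsilyloxy)benzyl]oxy}-5-(1,3-dioxolan-2-yl)-3-methoxyphenyl)acetate | COC(=O)Cc1cc(C2OCCO2)cc(OC)c1OCc1cc(OC)c(O[Si](C(C)C)(C(C)C)C(C)C)c(OC)c1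
F5 | step 4 | methyl 2-diazo-2-(2-{[3,5-dimethoxy-4-(triisopropylsilyloxy)benzyl]oxy}-5-(1,3-dioxolan-2-yl)-3-methoxyphenyl)acetate | COC(=O)C(=[N+]=[N-])c1cc(C2OCCO2)cc(OC)c1OCc1cc(OC)c(O[Si](C(C)C)(C(C)C)C(C)C)c(OC)c1
F6 | step 4 | methyl (2R,3S)-2-[3,5-dimethoxy-4-(triisopropylsilyloxy)phenyl]-5-(1,3-dioxolan-2-yl)-7-methoxy-2,3-dihydro-1-benzofuran-3-carboxylate (cis) | COc1cc([C@@H]2Oc3c(OC)cc(C4OCCO4)cc3[C@@H]2C(=O)OC)cc(OC)c1O[Si](C(C)C)(C(C)C)C(C)C
F7 | step 12 | (1R,2R)-1-[4-(tert-butyldimethylsilyloxy)-3-methoxyphenyl]-2-{4-[(2R,3S)-3-(tert-butyldimethylsilyloxymethyl)-5-(1,3-dioxolan-2-yl)-7-methoxy-2,3-dihydro-1-benzofuran-2-yl]-2,6-dimethoxyphenoxy}-3-(tert-butyldimethylsilyloxy)propan-1-ol (threo epimer of 20) | COc1cc([C@@H](O)[C@@H](CO[Si](C)(C)C(C)(C)C)Oc2c(OC)cc([C@@H]3Oc4c(OC)cc(C5OCCO5)cc4[C@H]3CO[Si](C)(C)C(C)(C)C)cc2OC)ccc1O[Si](C)(C)C(C)(C)C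
F8 | step 12 | (2R)-1-[4-(tert-butyldimethylsilyloxy)-3-methoxyphenyl]-2-{4-[(2R,3S)-3-(tert-butyldimethylsilyloxymethyl)-5-(1,3-dioxolan-2-yl)-7-methoxy-2,3-dihydro-1-benzofuran-2-yl]-2,6-dimethoxyphenoxy}-3-(tert-butyldimethylsilyloxy)propan-1-one | COc1cc(C(=O)[C@@H](CO[Si](C)(C)C(C)(C)C)Oc2c(OC)cc([C@@H]3Oc4c(OC)cc(C5OCCO5)cc4[C@H]3CO[Si](C)(C)C(C)(C)C)cc2OC)ccc1O[Si](C)(C)C(C)(C)C
F9 | step 8 | tert-butyl({(2R,3S)-2-[3,5-dimethoxy-4-(triisopropylsilyloxy)phenyl]-5-(1,3-dioxolan-2-yl)-7-methoxy-2,3-dihydro-1-benzofuran-3-yl}methoxy)dimethylsilane | COc1cc([C@@H]2Oc3c(OC)cc(C4OCCO4)cc3[C@H]2CO[Si](C)(C)C(C)(C)C)cc(OC)c1O[Si](C(C)C)(C(C)C)C(C)C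
F10 | step 8 | 4-[(2R,3S)-3-(tert-butyldimethylsilyloxymethyl)-5-(1,3-dioxolan-2-yl)-7-methoxy-2,3-dihydro-1-benzofuran-2-yl]-2,6-dimethoxyphenol | COc1cc([C@@H]2Oc3c(OC)cc(C4OCCO4)cc3[C@H]2CO[Si](C)(C)C(C)(C)C)cc(OC)c1O
F11 | step 8 | methyl (2S)-3-(tert-butyldimethylsilyloxy)-2-hydroxypropanoate | COC(=O)[C@@H](O)CO[Si](C)(C)C(C)(C)C
F12 | step 8 | methyl (2R)-2-{4-[(2R,3S)-3-(tert-butyldimethylsilyloxymethyl)-5-(1,3-dioxolan-2-yl)-7-methoxy-2,3-dihydro-1-benzofuran-2-yl]-2,6-dimethoxyphenoxy}-3-(tert-butyldimethylsilyloxy)propanoate | COC(=O)[C@@H](CO[Si](C)(C)C(C)(C)C)Oc1c(OC)cc([C@@H]2Oc3c(OC)cc(C4OCCO4)cc3[C@H]2CO[Si](C)(C)C(C)(C)C)cc1OC
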